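The plan rests on cutting the target back to the eremophilane hydrocarbon (+)-aristolochene, once the two esters and the oxygens at C3, C8 and C9 are removed. That hydrocarbon is then cut to an open C15 chain. The cyclase step exploits the sesquiterpene pattern of rings A and B: vicinal methyls on C4 and C5 and the isopropenyl group on C7. In one operation it forms C6–C7, C5–C10 and C5–C14, closes both six-membered rings and fixes C4, C5 and C7 absolutely. It also leaves the C9=C10 alkene as the handle for O8, O9 and H10. Its precursor is achiral (2E,6E)-farnesyl diphosphate, made from farnesol in two steps.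

Key step: step 3

Remark (numbering and faces): eremophilane numbering is used throughout, also for the open chain (C6 is the carbinol carbon of farnesol, C7=C11 the distal alkene); β is the face carrying the methyls C14 and C15; ring A is C1–C5/C10 and ring B is C5–C10.
Remark (order of events): (+)-aristolochene, (4S,5R,7S), has C4 and C5 of the target but the opposite C7; in the Δ9-en-8-one the 7α-isopropenyl group is equatorial and the more stable, so C7 is inverted only after the ring fusion is cis and O3 is in place.
Remark (assumptions): farnesyl diphosphate is drawn as the free acid but handled as its tris(ammonium) salt; a C3-selective P450 BM3 variant is assumed to be found by screening a mutant panel.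

Step 1
Reactants: 1 (2E,6E)-farnesol
Product: 2 (2E,6E)-farnesyl chloride
Conditions: NCS, Me2S, CH2Cl2, −40 °C to 0 °C
Reagents that add atoms: N-chlorosuccinimide, O=C1CCC(=O)N1Cl
Why: In this Corey–Kim-type chlorination the allylic hydroxyl is activated on sulfur and displaced by chloride in SN2 fashion under cold, neutral conditions, so neither allylic transposition nor E/Z scrambling should occur.

Step 2
Reactants: 2 (2E,6E)-farnesyl chloride
Product: 3 (2E,6E)-farnesyl diphosphate
Conditions: (n-Bu4N)3HP2O7, MeCN, rt; then Dowex 50W-X8 (NH4+ form), aq NH4HCO3/i-PrOH; cellulose chromatography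
Reagents that add atoms: tris(tetrabutylammonium) hydrogen diphosphate, CCCC[N+](CCCC)(CCCC)CCCC.CCCC[N+](CCCC)(CCCC)CCCC.CCCC[N+](CCCC)(CCCC)CCCC.OP(=O)([O-])OP(=O)([O-])[O-]
Why: This is the standard direct SN2 diphosphorylation of a primary allylic halide by the soluble diphosphate anion in a dipolar aprotic solvent, and it leaves the alkene geometry untouched.

Step 3
Reactants: 3 (2E,6E)-farnesyl diphosphate
Product: 5 (+)-aristolochene, via (S)-germacrene A 4 (not isolated)
Conditions: aristolochene synthase (Aspergillus terreus, recombinant from E. coli), MgCl2, Tris·HCl buffer pH 7.5, glycerol, pentane overlay, 30 °C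
Reagents that add atoms: none
Why: Mg2+-assisted ionisation of the diphosphate gives an allylic cation at C6 that is captured by the distal C7=C11 alkene (ten-membered ring, closure exo to that alkene, then loss of a C12 proton) to give enzyme-bound 4; reprotonation at C1 triggers transannular attack of C5 on C10, which divides the macrocycle into rings A and B (endo to the C4=C5 alkene for ring A, exo for ring B) and leaves a cation at C4. A 1,2-hydride shift from C5 to C4, a 1,2-shift of methyl C14 from C10 to C5 and loss of a C9 proton complete the cascade. This is the native reaction of a class 1 (metal-dependent, ionisation-initiated) sesquiterpene cyclase, that is, an enzymatic cation–olefin bicyclisation with Wagner–Meerwein shifts, and it is known for exactly this substrate. C7 is set by the face of the distal alkene that the folded chain offers to C6, while C4 and C5 are set because hydride and methyl migrate suprafacially on opposite faces of the bicyclic cation (H on the α face, C14 on the β face), which places C15 and C14 cis; the absolute sense comes only from the chiral active-site contour, since 3 is achiral. The step needs a single folding mode, no early release of 4 and loss of H9 rather than H1; the E geometry of both internal alkenes and the spacing of the methyl branches in 3 bring the reacting carbons within bonding distance, and this enzyme is chosen for its high product fidelity.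

Step 4
Reactants: 5 (+)-aristolochene
Product: 6 (4S,5R,7S)-eremophila-9,11-dien-8-one (isopropenyl α)
Conditions: Cl4NHPI (cat.), t-BuOOH, pyridine, LiClO4, acetone, carbon electrodes, constant current, undivided cell, rt
Reagents that add atoms: tert-butyl hydroperoxide, CC(C)(C)OO
Why: In Δ5-steroids and in valencene this mediated electrochemical radical allylic C–H oxidation attacks the ring CH2 next to the CH= end of the trisubstituted alkene and spares an isopropenyl group, so C8 rather than C1 should become the ketone, while the weak base pyridine leaves C7 and the side-chain alkene in place.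

Step 5
Reactants: 6 (4S,5R,7S)-eremophila-9,11-dien-8-one
Product: 7 3α-hydroxyeremophila-9,11-dien-8-one (isopropenyl α; petasol)
Conditions: P450 BM3 variant (E. coli lysate), NADP+ (cat.), phosphite dehydrogenase, Na2HPO3, air, K2HPO4/KH2PO4 buffer pH 8, DMSO (2%), 25 °C
Reagents that add atoms: dioxygen, O=O
Why: Cytochrome P450 C–H hydroxylation (hydrogen abstraction by the oxoiron haem and oxygen rebound with retention) is the reaction type by which engineered BM3 variants hydroxylate C3 of carbonyl-anchored decalin terpenoids, and with the C8 carbonyl as polar anchor ring A should point at the haem so that the exposed equatorial 3α-H is replaced by the equatorial 3α-OH, site and face being fixed by the protein pocket.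

Step 6
Reactants: 7 3α-hydroxyeremophila-9,11-dien-8-one
Product: 9 3α-hydroxy-7αH,10βH-eremophil-11-en-8-one (cis-decalone with isopropenyl β), via 7α-isopropenyl ketone 8 (not isolated)
Conditions: [(Ph3P)CuH]6, H2O, degassed toluene, rt; then K2CO3, MeOH, rt, stopped when the epimer ratio is constant
Reagents that add atoms: none
Why: In this conjugate reduction with Stryker's reagent followed by base-mediated epimerisation, copper hydride, like organocuprates, adds to angular-methyl octalones syn to the angular methyl, so hydride should reach C10 from the β face and give cis-fused 8 without touching the isolated alkene or the free alcohol, and reversible enolisation then inverts C7 because only 9 can hold C15, O3 and the isopropenyl group all equatorial in one chair–chair form (C14 axial on ring A, C4 axial on ring B), whereas 8 must either keep the isopropenyl group syn-axial to C4 or flip and put O3 syn-axial to C6.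

Step 7
Reactants: 9 3α-hydroxy-7αH,10βH-eremophil-11-en-8-one; 10 angelic acid
Product: 12 3α-angeloyloxy-7αH,10βH-eremophil-11-en-8-one, via mixed anhydride 11 (not isolated)
Conditions: 10, 2,4,6-Cl3C6H2COCl, Et3N, toluene, rt; then 9, toluene, 80 °C
Reagents that add atoms: 2,4,6-trichlorobenzoyl chloride, O=C(Cl)c1c(Cl)cc(Cl)cc1Cl (its atoms stay only in intermediate 11)
Why: In this Yamaguchi esterification run without DMAP the equatorial 3α-OH attacks the less hindered angeloyl carbonyl of preformed 11, a protocol known to transfer the angeloyl group without Z to E isomerisation, and the C3–O bond is not broken, so the configuration is retained.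

Step 8
Reactants: 12 3α-angeloyloxy-7αH,10βH-eremophil-11-en-8-one
Product: 14 3α-angeloyloxy-9β-hydroxy-7αH,10βH-eremophil-11-en-8-one, via potassium enolate 13 (not isolated)
Conditions: KN(SiMe3)2, THF, −78 °C (12 added to the base); then 2-(phenylsulfonyl)-3-phenyloxaziridine, −78 °C; AcOH quench
Reagents that add atoms: 2-(phenylsulfonyl)-3-phenyloxaziridine, O=S(=O)(c1ccccc1)N1OC1c1ccccc1; KN(SiMe3)2, C[Si](C)(C)[N-][Si](C)(C)C.[K+] (potassium only in intermediate 13)
Why: In this kinetic enolisation and Davis oxaziridine hydroxylation the bulky amide should take a proton from the C9 methylene rather than the tertiary C7–H (cis-fused 2-decalones of the 5β-3-ketosteroid type also enolise towards the ring fusion) and should leave the less acidic ester γ-protons alone at −78 °C, and the oxidant should approach C9 of 13 from the convex β face because C4 of ring A covers the α face, giving the equatorial 9β-alcohol, which is also the more stable epimer.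

Step 9
Reactants: 14 3α-angeloyloxy-9β-hydroxy-7αH,10βH-eremophil-11-en-8-one; 15 3-methylbut-2-enoic acid (senecioic acid)
Product: 16 3α-angeloyloxy-9β-senecioyloxy-7αH,10βH-eremophil-11-en-8-one (target)
Conditions: 15, DCC, DMAP (cat.), CH2Cl2, 0 °C to rt
Reagents that add atoms: none
Why: Steglich esterification acylates the secondary α-ketol under near-neutral conditions and avoids the acid chloride/amine route, whose vinylketene pathway would deconjugate the senecioyl group, while C7 and C9 already hold their more stable equatorial configurations.

Compound list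
1 | (2E,6E)-farnesol | CC(C)=CCC/C(C)=C/CC/C(C)=C/CO | starting material
2 | (2E,6E)-farnesyl chloride | CC(C)=CCC/C(C)=C/CC/C(C)=C/CCl | intermediate
3 | (2E,6E)-farnesyl diphosphate (free acid drawn, tris(ammonium) salt handled) | CC(C)=CCC/C(C)=C/CC/C(C)=C/COP(=O)(O)OP(=O)(O)O | intermediate
4 | (S)-germacrene A, (1(10)E,4E)-germacra-1(10),4,11-triene, enzyme-bound | C=C(C)[C@H]1CC/C(C)=C/CC/C(C)=C/C1 | intermediate
5 | (+)-aristolochene, (4S,5R,7S)-eremophila-9,11-diene (methyls β, isopropenyl α) | C=C(C)[C@@H]1C[C@@]2(C)C(CCC[C@@H]2C)=CC1 | intermediate
6 | (4S,5R,7S)-eremophila-9,11-dien-8-one (isopropenyl α) | C=C(C)[C@@H]1C[C@@]2(C)C(CCC[C@@H]2C)=CC1=O | intermediate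
7 | 3α-hydroxyeremophila-9,11-dien-8-one (isopropenyl α; petasol) | C=C(C)[C@@H]1C[C@@]2(C)C(CC[C@@H](O)[C@@H]2C)=CC1=O | intermediate
8 | 3α-hydroxy-7βH,10βH-eremophil-11-en-8-one (cis-decalone, isopropenyl α) | C=C(C)[C@@H]1C[C@@]2(C)[C@H](CC[C@@H](O)[C@@H]2C)CC1=O | intermediate
9 | 3α-hydroxy-7αH,10βH-eremophil-11-en-8-one (cis-decalone, isopropenyl β) | C=C(C)[C@H]1C[C@@]2(C)[C@H](CC[C@@H](O)[C@@H]2C)CC1=O | intermediate
10 | angelic acid, (Z)-2-methylbut-2-enoic acid | C/C=C(/C)C(=O)O | starting material
11 | angelic 2,4,6-trichlorobenzoic anhydride | C/C=C(/C)C(=O)OC(=O)c1c(Cl)cc(Cl)cc1Cl | intermediate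
12 | 3α-angeloyloxy-7αH,10βH-eremophil-11-en-8-one | C=C(C)[C@H]1C[C@@]2(C)[C@H](CC[C@@H](OC(=O)/C(C)=C\C)[C@@H]2C)CC1=O | intermediate
13 | potassium Δ8(9)-enolate of 12 | C=C(C)[C@H]1C[C@@]2(C)[C@H](CC[C@@H](OC(=O)/C(C)=C\C)[C@@H]2C)C=C1[O-].[K+] | intermediate
14 | 3α-angeloyloxy-9β-hydroxy-7αH,10βH-eremophil-11-en-8-one | C=C(C)[C@H]1C[C@@]2(C)[C@H](CC[C@@H](OC(=O)/C(C)=C\C)[C@@H]2C)[C@@H](O)C1=O | intermediate
15 | 3-methylbut-2-enoic acid (senecioic acid) | CC(C)=CC(=O)O | starting material
16 | (3R,4R,5R,7R,9R,10S)-3α-angeloyloxy-9β-senecioyloxy-7αH,10βH-eremophil-11-en-8-one | C=C(C)[C@H]1C[C@@]2(C)[C@H](CC[C@@H](OC(=O)/C(C)=C\C)[C@@H]2C)[C@@H](OC(=O)C=C(C)C)C1=O | target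

Total step count: 9. Longest linear sequence: 9 steps (1 to 16).

Steps most likely to fail

Step 5. The oxygenase may show poor site selectivity, transferring oxygen to the allylic C1–H bonds or to the isopropenyl alkene instead of C3–H. The fallback sets out from 6 and comes back at 8.
- The first stage of step 6 ([(Ph3P)CuH]6, wet toluene) is run on 6 first. It gives the saturated cis-fused ketone 7βH,10βH-eremophil-11-en-8-one F1.
- In F1, C1 is no longer allylic and the folded skeleton offers ring A to the haem in a different way.
- F1 is then hydroxylated, with the enzyme panel or a hydroxylating fungal culture, to give 8.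
- K2CO3/MeOH converts 8 into 9 as in step 6.

Step 6. Hydride delivery to C10 may show poor facial selectivity (trans fusion), or the side-chain alkene may drift into conjugation during the equilibration. The fallback sets out from 7 and comes back at 9.
- The alkene is moved into conjugation on purpose with DBU in CH2Cl2 to give the cross-conjugated dienone 3α-hydroxyeremophila-7(11),9-dien-8-one (isopetasol) F2.
- Heterogeneous hydrogenation (H2, Pd/C, pyridine) gives cis-decalones from such octalones and should leave the tetrasubstituted C7=C11 bond. It saturates only C9=C10 and gives 3α-hydroxy-10βH-eremophil-7(11)-en-8-one F3.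
- Deconjugation follows: LiN(i-Pr)2 (two equivalents), THF, −78 °C, then kinetic α-protonation of the extended enolate with AcOH. This restores the isopropenyl ketone.
- The K2CO3/MeOH stage of step 6 settles C7 as in 9.

Step 8. Enolisation may show poor regioselectivity (C7 against C9), or the enolates may equilibrate before oxygen transfer. The fallback sets out from 7 and comes back at 16. It draws the enolate position from the enone instead of from a deprotonation.
- Yamaguchi angeloylation of 7 gives 3α-angeloyloxyeremophila-9,11-dien-8-one (petasin) F4.
- Catalytic [(Ph3P)CuH]6 with PhMe2SiH in toluene performs a 1,4-hydrosilylation. The α-branched, trisubstituted angelate is expected to react far more slowly than the enone. The product is the regiodefined cis-fused Δ8(9) dimethylphenylsilyl enol ether F5.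
- Rubottom oxidation with dimethyldioxirane at −78 °C and a mild acid work-up give the 9-hydroxy ketone with α-isopropenyl group F6.
- DCC/DMAP esterification with 15 gives the 7-epimer of the target F7.
- DBU in toluene then equilibrates C7 (and C9, if needed) to the all-equatorial 16.

Further compounds
F1 | step 5 | 7βH,10βH-eremophil-11-en-8-one (cis-decalone, isopropenyl α, no O3) | C=C(C)[C@@H]1C[C@@]2(C)[C@H](CCC[C@@H]2C)CC1=O
F2 | step 6 | 3α-hydroxyeremophila-7(11),9-dien-8-one (isopetasol) | CC(C)=C1C[C@@]2(C)C(CC[C@@H](O)[C@@H]2C)=CC1=O
F3 | step 6 | 3α-hydroxy-10βH-eremophil-7(11)-en-8-one | CC(C)=C1C[C@@]2(C)[C@H](CC[C@@H](O)[C@@H]2C)CC1=O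
F4 | step 8 | 3α-angeloyloxyeremophila-9,11-dien-8-one (petasin) | C=C(C)[C@@H]1C[C@@]2(C)C(CC[C@@H](OC(=O)/C(C)=C\C)[C@@H]2C)=CC1=O
F5 | step 8 | 3α-angeloyloxy-8-(dimethylphenylsilyloxy)-7βH,10βH-eremophila-8,11-diene | C=C(C)[C@@H]1C[C@@]2(C)[C@H](CC[C@@H](OC(=O)/C(C)=C\C)[C@@H]2C)C=C1O[Si](C)(C)c1ccccc1
F6 | step 8 | 3α-angeloyloxy-9β-hydroxy-7βH,10βH-eremophil-11-en-8-one | C=C(C)[C@@H]1C[C@@]2(C)[C@H](CC[C@@H](OC(=O)/C(C)=C\C)[C@@H]2C)[C@@H](O)C1=O
F7 | step 8 | 3α-angeloyloxy-9β-senecioyloxy-7βH,10βH-eremophil-11-en-8-one (7-epimer of 16) | C=C(C)[C@@H]1C[C@@]2(C)[C@H](CC[C@@H](OC(=O)/C(C)=C\C)[C@@H]2C)[C@@H](OC(=O)C=C(C)C)C1=O
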